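(The constants stand for no real mixture; no experiment stands behind them.)

Time is the question here: how far the substrate gets in 4.0 d. Gas dissolves as reagent. Free catalyst turns substrate into open intermediate, and second catalyst takes that up as catalyst intermediate, which reagent turns into product, giving second catalyst back. Reagent also ties free catalyst up as idle complex.

    gas ⇌ reagent, rate k1*(csat - [reagent]) (k1 = 0.0043 /s, csat = 1.9 mM)
    second catalyst + open intermediate ⇌ catalyst intermediate (K2 = 12 /M, k2 = 0.049 /M/s)
    reagent + catalyst intermediate → second catalyst + product (k3 = 0.74 /M/s)
    substrate + free catalyst ⇌ free catalyst + open intermediate (K4 = 6.1, k4 = 0.011 /M/s)
    reagent + free catalyst ⇌ idle complex, settled at all times (K5 = 1300 /M)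

substrate 0.050 M; gas 1.9 mM (held); free catalyst 0.50 mM; second catalyst 2.5 mM; time 4.0 d

- the product standing at 4.0 d, as a percentage of the substrate charged
- the change that raises the amount of product at 4.0 d, in percent of the substrate charged most ("none" if none brings more than 2 percentage points) (Monday's / Wednesday's / Sunday's / none)
- amount of product at 4.0 d, in percent of the substrate charged, after Wednesday's

*Where does it end?* With the gas held, I expect substrate to end as product, so the real question is how fast.

*How much reagent do you count on?* Step 1 fills the solution in about 3.88 min, far shorter than the run, so I take reagent at saturation. Balance then leaves 28.8% of the catalyst free.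

*And the speed?* I use the opening rate: the share of remaining substrate opened per day, which is the opening step's constant times the free catalyst standing, 0.137 /d. This makes the step pseudo-first-order, and it leaves 57.8% of the substrate.

*But opened is not yet product.* True. Of what second catalyst takes up, 25.6% goes on to product. With second catalyst as charged, the open intermediate drains at 2.71 /d, faster than the opening rate, so opening is the rate-limiting step. Open intermediate then stands at 5.05% of the remaining substrate, and product comes to 39.3%.

*Which change?* Wednesday's doubles the opening rate and gives 63.2%, more than the plain flask. Monday's takes the opening rate down to 0.584 of its value, and Sunday's coefficient does not appear in it. I choose Wednesday's.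

The forecast says 38%, Wednesday's, and 61% after Wednesday's, holding that “the reagent sits near saturation and ties up about 70% of the free catalyst”.

The simulation gives 38.9%, Wednesday's as the best change, and 62.3% after it. The gains are 23 percentage points for Wednesday's, −13 points for Monday's and −0.082 points for Sunday's.

In the flask, free catalyst read 28.9% of its charge at 0.400 d and 28.9% at 4.00 d, while substrate fell from 94.6% to 57.9% of the charge, close to the 57.8% the opening rate leaves. Meanwhile open intermediate read 3.25%, 4.11% and 3.13%, and product rose through 2.06% and 19.8% to 38.9%. For the same flask read at 6.0 d, the opening rate leaves 44.0% of the substrate and so gives 53.8% product. The computed flask holds 44% substrate and 53.5% product.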